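**Plan**
- The depside ester C–O bond between the ring A carbonyl and the C4 oxygen of ring B is cut first, giving a protected ring A acid and a ring B phenol.
- In ring B the carboxyl carbon C1 sits between the methoxy carbon C2 and the pentyl carbon C6. This is the pattern left when pentyllithium and then CO2 add across a C1–C6 aryne with OMe on the neighbouring C2, so the C6–pentyl and C1–CO2H bonds are cut together.
- In ring A the ArCH2–C(=O) bond of the 2-oxoheptyl chain is cut (lateral lithiation of an orsellinate, acylation with a hexanoic Weinreb amide). The ketone travels as a dioxolane and the phenol as a benzyl ether.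
- Forward: no ring is formed at any stage. Ring B is elaborated in steps 1–6, ring A in steps 7–12, the two are esterified in step 13 and unmasked in steps 14–15.
- The target has no stereocentre and no stereogenic double bond, so no stereocontrol is needed.

Key step: step 4

Remark: ring B is numbered from its carboxyl carbon (C1). The ring A ketone is masked because an activated 2-(2-oxoalkyl)benzoic acid would close to an isocoumarin.

**Route**

Step 1
Reactants: 1 1-fluoro-3,5-dimethoxybenzene
Product: 3 3-fluoro-5-methoxyphenol, via dibromo(3-fluoro-5-methoxyphenoxy)borane 2 (not isolated)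
Conditions: BBr3 (1.0 equiv), CH2Cl2, -78 °C to rt; then H2O
Reagents that add atoms: none
Why: Lewis acid cleavage of an aryl methyl ether with a limited amount of BBr3 should favour the mono-phenol, which is separated from unchanged 1 and from the diol by base extraction and chromatography.

Step 2
Reactants: 3 3-fluoro-5-methoxyphenol
Product: 4 (3-fluoro-5-methoxyphenoxy)triisopropylsilane
Conditions: iPr3SiCl, imidazole, DMF, rt
Reagents that add atoms: chlorotriisopropylsilane, CC(C)[Si](Cl)(C(C)C)C(C)C
Why: Imidazole-promoted silylation of a phenol should install a bulky, poorly coordinating silyl ether that withstands alkyllithiums.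

Step 3
Reactants: 5 1-chloropentane
Product: 6 pentyllithium
Conditions: Li metal (2.2 equiv, containing about 1% Na), hexane, reflux; filtered and titrated
Reagents that add atoms: lithium, [Li]
Why: Reductive lithiation of a primary alkyl chloride with lithium metal in a hydrocarbon is the standard preparation of primary alkyllithiums.

Step 4
Reactants: 4 (3-fluoro-5-methoxyphenoxy)triisopropylsilane; 6 pentyllithium; 7 carbon dioxide
Product: 11 2-methoxy-6-pentyl-4-(triisopropylsilyloxy)benzoic acid, via [2-fluoro-6-methoxy-4-(triisopropylsilyloxy)phenyl]lithium 8 (not isolated), via 3-methoxy-5-(triisopropylsilyloxy)benzyne 9 (not isolated), via [2-methoxy-6-pentyl-4-(triisopropylsilyloxy)phenyl]lithium 10 (not isolated)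
Conditions: 6 (2.5 equiv), THF, -78 °C to -10 °C; CO2 (7), -78 °C to rt; then cold 1 M HCl
Reagents that add atoms: none
Why: One equivalent of pentyllithium removes the proton between fluorine and methoxy to give 8, which loses LiF on warming to aryne 9; a second equivalent adds to the aryne carbon remote from methoxy to give aryllithium 10, and CO2 converts 10 into the carboxylate, protonated on work-up. The closest known reaction type is the generation of 3-alkoxyarynes from 3-fluoroanisoles with alkyllithiums, followed by carbolithiation and electrophilic quench, used here as an aryne 1,2-difunctionalization that forms the C6–pentyl and C1–carboxyl bonds of ring B. No ring is closed and no stereocentre is created. The site of lithiation is secured by the combined acidifying and lithium-binding effect of fluorine and methoxy, while the bulky silyloxy group keeps the other CH next to fluorine and the CH between the two oxygens quiet. The direction of addition is secured by the methoxy group beside the triple bond, which stabilizes the carbanion on the adjacent carbon and distorts the aryne toward attack at the far carbon. Excess pentyllithium and gradual warming should keep 10 from adding to 9, and the hindered silyl ether is inert to the alkyllithium.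

Step 5
Reactants: 11 2-methoxy-6-pentyl-4-(triisopropylsilyloxy)benzoic acid
Product: 12 benzyl 2-methoxy-6-pentyl-4-(triisopropylsilyloxy)benzoate
Conditions: BnBr, KHCO3, DMF, rt
Reagents that add atoms: benzyl bromide, BrCc1ccccc1
Why: Carboxylate O-alkylation (SN2 at benzyl bromide) is indifferent to the two ortho substituents, and bicarbonate is too weak a base to cleave the aryl silyl ether.

Step 6
Reactants: 12 benzyl 2-methoxy-6-pentyl-4-(triisopropylsilyloxy)benzoate
Product: 13 benzyl 4-hydroxy-2-methoxy-6-pentylbenzoate
Conditions: Bu4NF, AcOH, THF, 0 °C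
Reagents that add atoms: none
Why: Fluoride-driven desilylation of an aryl silyl ether, buffered with acetic acid, should free the C4 phenol without touching the benzyl ester.

Step 7
Reactants: 14 methyl 2,4-dihydroxy-6-methylbenzoate (methyl orsellinate)
Product: 15 methyl 2-hydroxy-4-methoxy-6-methylbenzoate
Conditions: MeI (1.05 equiv), K2CO3, acetone, reflux
Reagents that add atoms: iodomethane, CI
Why: Williamson etherification should select the 4-hydroxyl because the 2-hydroxyl is hydrogen-bonded to the ester carbonyl and is less acidic and less nucleophilic.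

Step 8
Reactants: 15 methyl 2-hydroxy-4-methoxy-6-methylbenzoate
Product: 16 methyl 2-(benzyloxy)-4-methoxy-6-methylbenzoate
Conditions: BnBr, K2CO3, DMF, 60 °C
Reagents that add atoms: benzyl bromide, BrCc1ccccc1
Why: Williamson etherification under more forcing conditions should alkylate the remaining hydrogen-bonded phenol.

Step 9
Reactants: 17 hexanoyl chloride
Product: 18 N-methoxy-N-methylhexanamide
Conditions: MeNH(OMe)·HCl, Et3N, CH2Cl2, 0 °C to rt
Reagents that add atoms: N,O-dimethylhydroxylamine hydrochloride, CNOC.Cl
Why: N-Acylation of the hydroxylamine by the acid chloride is the standard preparation of a Weinreb amide.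

Step 10
Reactants: 16 methyl 2-(benzyloxy)-4-methoxy-6-methylbenzoate; 18 N-methoxy-N-methylhexanamide
Product: 20 methyl 2-(benzyloxy)-4-methoxy-6-(2-oxoheptyl)benzoate, via [3-(benzyloxy)-5-methoxy-2-(methoxycarbonyl)benzyl]lithium 19 (not isolated)
Conditions: LiN(iPr)2 (2 equiv), THF, -78 °C; then 18, -78 °C to -40 °C; then 1 M HCl, 0 °C
Reagents that add atoms: none
Why: Lateral lithiation of the ortho-toluate gives a benzylic anion stabilized as an ester dienolate and shielded from self-condensation by the doubly flanked ester, and Weinreb ketone synthesis with 18 should stop at the ketone.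

Step 11
Reactants: 20 methyl 2-(benzyloxy)-4-methoxy-6-(2-oxoheptyl)benzoate
Product: 21 methyl 2-(benzyloxy)-4-methoxy-6-[(2-pentyl-1,3-dioxolan-2-yl)methyl]benzoate
Conditions: Me3SiOCH2CH2OSiMe3, Me3SiOSO2CF3 (cat.), CH2Cl2, -78 °C to -20 °C; then pyridine, aq. NaHCO3
Reagents that add atoms: 1,2-bis(trimethylsilyloxy)ethane, C[Si](C)(C)OCCO[Si](C)(C)C
Why: Noyori ketalization runs cold and aprotic, so the ketone should be masked without the hot protic acid that would drive enol-lactonization onto the neighbouring ester.

Step 12
Reactants: 21 methyl 2-(benzyloxy)-4-methoxy-6-[(2-pentyl-1,3-dioxolan-2-yl)methyl]benzoate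
Product: 22 2-(benzyloxy)-4-methoxy-6-[(2-pentyl-1,3-dioxolan-2-yl)methyl]benzoic acid
Conditions: KOH, DMSO/H2O (4:1), 80 °C; then cold 1 M HCl to pH 3–4, rapid extraction
Reagents that add atoms: potassium hydroxide, [K+].[OH-]
Why: Saponification with poorly solvated hydroxide in aqueous DMSO is the usual answer to doubly ortho-substituted methyl benzoates, and the dioxolane, benzyl ether and aryl methyl ether are stable to base.

Step 13
Reactants: 22 2-(benzyloxy)-4-methoxy-6-[(2-pentyl-1,3-dioxolan-2-yl)methyl]benzoic acid; 13 benzyl 4-hydroxy-2-methoxy-6-pentylbenzoate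
Product: 23 4-[(benzyloxy)carbonyl]-3-methoxy-5-pentylphenyl 2-(benzyloxy)-4-methoxy-6-[(2-pentyl-1,3-dioxolan-2-yl)methyl]benzoate
Conditions: DCC, 4-(dimethylamino)pyridine (cat.), CH2Cl2, 0 °C to rt
Reagents that add atoms: none
Why: Steglich esterification (carbodiimide activation with nucleophilic catalysis) should acylate the unhindered, fairly acidic phenol under neutral conditions that spare the dioxolane and the benzyl ester.

Step 14
Reactants: 23 4-[(benzyloxy)carbonyl]-3-methoxy-5-pentylphenyl 2-(benzyloxy)-4-methoxy-6-[(2-pentyl-1,3-dioxolan-2-yl)methyl]benzoate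
Product: 24 4-[(benzyloxy)carbonyl]-3-methoxy-5-pentylphenyl 2-(benzyloxy)-4-methoxy-6-(2-oxoheptyl)benzoate
Conditions: p-toluenesulfonic acid monohydrate (cat.), acetone/H2O, rt
Reagents that add atoms: water, O
Why: Acid-catalysed ketal hydrolysis of a dialkyl ketone dioxolane is fast at room temperature, well below what is needed to cleave the hindered aryl ester or the benzyl ester.

Step 15
Reactants: 24 4-[(benzyloxy)carbonyl]-3-methoxy-5-pentylphenyl 2-(benzyloxy)-4-methoxy-6-(2-oxoheptyl)benzoate
Product: 25 confluentic acid, 4-{[2-hydroxy-4-methoxy-6-(2-oxoheptyl)benzoyl]oxy}-2-methoxy-6-pentylbenzoic acid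
Conditions: H2 (1 atm), Pd/C, EtOAc, rt
Reagents that add atoms: none
Why: Catalytic hydrogenolysis should cleave the benzyl ether and the benzyl ester together under neutral conditions, leaving the depside ester, the dialkyl ketone and both methyl ethers intact.

**Compound list**
1 | 1-fluoro-3,5-dimethoxybenzene | COc1cc(F)cc(OC)c1 | starting material
2 | dibromo(3-fluoro-5-methoxyphenoxy)borane | COc1cc(F)cc(OB(Br)Br)c1 | intermediate
3 | 3-fluoro-5-methoxyphenol | COc1cc(O)cc(F)c1 | intermediate
4 | (3-fluoro-5-methoxyphenoxy)triisopropylsilane | COc1cc(F)cc(O[Si](C(C)C)(C(C)C)C(C)C)c1 | intermediate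
5 | 1-chloropentane | CCCCCCl | starting material
6 | pentyllithium | [Li]CCCCC | intermediate
7 | carbon dioxide | O=C=O | starting material
8 | [2-fluoro-6-methoxy-4-(triisopropylsilyloxy)phenyl]lithium | COc1cc(O[Si](C(C)C)(C(C)C)C(C)C)cc(F)c1[Li] | intermediate
9 | 3-methoxy-5-(triisopropylsilyloxy)benzyne | COC1=CC(O[Si](C(C)C)(C(C)C)C(C)C)=CC#C1 | intermediate
10 | [2-methoxy-6-pentyl-4-(triisopropylsilyloxy)phenyl]lithium | CCCCCc1cc(O[Si](C(C)C)(C(C)C)C(C)C)cc(OC)c1[Li] | intermediate
11 | 2-methoxy-6-pentyl-4-(triisopropylsilyloxy)benzoic acid | CCCCCc1cc(O[Si](C(C)C)(C(C)C)C(C)C)cc(OC)c1C(=O)O | intermediate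
12 | benzyl 2-methoxy-6-pentyl-4-(triisopropylsilyloxy)benzoate | CCCCCc1cc(O[Si](C(C)C)(C(C)C)C(C)C)cc(OC)c1C(=O)OCc1ccccc1 | intermediate
13 | benzyl 4-hydroxy-2-methoxy-6-pentylbenzoate | CCCCCc1cc(O)cc(OC)c1C(=O)OCc1ccccc1 | intermediate
14 | methyl 2,4-dihydroxy-6-methylbenzoate (methyl orsellinate) | COC(=O)c1c(C)cc(O)cc1O | starting material
15 | methyl 2-hydroxy-4-methoxy-6-methylbenzoate | COC(=O)c1c(C)cc(OC)cc1O | intermediate
16 | methyl 2-(benzyloxy)-4-methoxy-6-methylbenzoate | COC(=O)c1c(C)cc(OC)cc1OCc1ccccc1 | intermediate
17 | hexanoyl chloride | CCCCCC(=O)Cl | starting material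
18 | N-methoxy-N-methylhexanamide | CCCCCC(=O)N(C)OC | intermediate
19 | [3-(benzyloxy)-5-methoxy-2-(methoxycarbonyl)benzyl]lithium | [Li]Cc1cc(OC)cc(OCc2ccccc2)c1C(=O)OC | intermediate
20 | methyl 2-(benzyloxy)-4-methoxy-6-(2-oxoheptyl)benzoate | CCCCCC(=O)Cc1cc(OC)cc(OCc2ccccc2)c1C(=O)OC | intermediate
21 | methyl 2-(benzyloxy)-4-methoxy-6-[(2-pentyl-1,3-dioxolan-2-yl)methyl]benzoate | CCCCCC1(Cc2cc(OC)cc(OCc3ccccc3)c2C(=O)OC)OCCO1 | intermediate
22 | 2-(benzyloxy)-4-methoxy-6-[(2-pentyl-1,3-dioxolan-2-yl)methyl]benzoic acid | CCCCCC1(Cc2cc(OC)cc(OCc3ccccc3)c2C(=O)O)OCCO1 | intermediate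
23 | 4-[(benzyloxy)carbonyl]-3-methoxy-5-pentylphenyl 2-(benzyloxy)-4-methoxy-6-[(2-pentyl-1,3-dioxolan-2-yl)methyl]benzoate | CCCCCC1(Cc2cc(OC)cc(OCc3ccccc3)c2C(=O)Oc2cc(CCCCC)c(C(=O)OCc3ccccc3)c(OC)c2)OCCO1 | intermediate
24 | 4-[(benzyloxy)carbonyl]-3-methoxy-5-pentylphenyl 2-(benzyloxy)-4-methoxy-6-(2-oxoheptyl)benzoate | CCCCCC(=O)Cc1cc(OC)cc(OCc2ccccc2)c1C(=O)Oc1cc(CCCCC)c(C(=O)OCc2ccccc2)c(OC)c1 | intermediate
25 | confluentic acid, 4-{[2-hydroxy-4-methoxy-6-(2-oxoheptyl)benzoyl]oxy}-2-methoxy-6-pentylbenzoic acid | CCCCCC(=O)Cc1cc(OC)cc(O)c1C(=O)Oc1cc(CCCCC)c(C(=O)O)c(OC)c1 | target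

**Count and risks**

Total step count: 15. Longest linear sequence: 8 steps (steps 1, 2, 4, 5, 6, 13, 14, 15; the ring A branch through steps 7, 8, 10, 11, 12 is equally long).

Steps most likely to fail:

Step 4. The aryllithium 10 may add to aryne 9 that is still being formed, or be protonated by the solvent before carboxylation, and lithiation may stray to the other ring positions. The fallback sets out from 4 and returns at 11 without an aryne. Compound 4 is lithiated with pentyllithium 6 (1.05 equiv) in THF held at -78 °C, where 8 does not lose LiF, and quenched cold with CO2 to give 2-fluoro-6-methoxy-4-(triisopropylsilyloxy)benzoic acid F1. F1 is then treated with 6 (about 2.5 equiv, THF, -78 °C to 0 °C): the first equivalent forms the lithium carboxylate and the next displaces fluoride by carboxylate-assisted addition–elimination, a known nucleophilic aromatic substitution on unprotected ortho-fluorobenzoic acids. This should give 11 with the pentyl group fixed at the former C–F carbon.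

Step 13. Acylation of the phenol by the doubly ortho-substituted acid may be slow enough that acyl migration within the carbodiimide-activated acid consumes it. The fallback sets out from 22 and returns at 23. Cyanuric fluoride and pyridine in CH2Cl2 convert 22 into 2-(benzyloxy)-4-methoxy-6-[(2-pentyl-1,3-dioxolan-2-yl)methyl]benzoyl fluoride F2, an isolable and sterically small acyl donor. F2 is then combined with phenol 13 and Cs2CO3 in MeCN, so that a preformed phenoxide attacks the acyl fluoride.

Step 12. Hydrolysis of the ester shielded on both sides may stall, or the dioxolane may be lost during acidification and the freed ketone may then lactonize onto the acid. The fallback sets out from 21 and returns at 22 by a redox sequence in place of hydrolysis. LiAlH4 in THF at 0 °C reduces the ester to {2-(benzyloxy)-4-methoxy-6-[(2-pentyl-1,3-dioxolan-2-yl)methyl]phenyl}methanol F3. MnO2 in CH2Cl2 oxidizes the benzylic alcohol to 2-(benzyloxy)-4-methoxy-6-[(2-pentyl-1,3-dioxolan-2-yl)methyl]benzaldehyde F4. Pinnick oxidation (NaClO2, NaH2PO4, 2-methyl-2-butene, t-BuOH/H2O) then gives 22 at a buffered pH that the dioxolane tolerates.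

**Further compounds**
F1 | step 4 | 2-fluoro-6-methoxy-4-(triisopropylsilyloxy)benzoic acid | COc1cc(O[Si](C(C)C)(C(C)C)C(C)C)cc(F)c1C(=O)O
F2 | step 13 | 2-(benzyloxy)-4-methoxy-6-[(2-pentyl-1,3-dioxolan-2-yl)methyl]benzoyl fluoride | CCCCCC1(Cc2cc(OC)cc(OCc3ccccc3)c2C(=O)F)OCCO1
F3 | step 12 | {2-(benzyloxy)-4-methoxy-6-[(2-pentyl-1,3-dioxolan-2-yl)methyl]phenyl}methanol | CCCCCC1(Cc2cc(OC)cc(OCc3ccccc3)c2CO)OCCO1
F4 | step 12 | 2-(benzyloxy)-4-methoxy-6-[(2-pentyl-1,3-dioxolan-2-yl)methyl]benzaldehyde | CCCCCC1(Cc2cc(OC)cc(OCc3ccccc3)c2C=O)OCCO1
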